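**Strategy**

Everything rests on cutting the C11–C12 single bond (chain numbered C1 at the ethyl terminus to C19; oxolane carbons C20–C23), the sp2–sp2 link between the C8–C11 dienyl 1,2-dione and the C12–C19 tetraene on the ring. One three-component Stille operation stitches iodo-enedione 26 (C1–C9), (E)-1,2-bis(tributylstannyl)ethene 20 (C10–C11) and the unprotected tetraenyl iodide 15 (C12–C23): the dienylstannane formed in the flask is joined to 15 at C11–C12 and the target results directly. The step exploits that C11 and C12 are unsubstituted E-alkene CH carbons remote from every stereocenter and that the C6/C7 dione deactivates the intermediate stannane. The precursors are an iodovinyl dione made by a double Weinreb acylation and an iodotetraene grown on a Mukaiyama-cyclized oxolane.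

Key step: step 17

Remark: 2-deoxy-L-ribose and (R)-2-methylbutan-1-ol are taken as commercial single enantiomers; all polyene intermediates are handled under argon with exclusion of light.

**Route**

Step 1
Reactants: 1 2-deoxy-L-ribose
Product: 2 3,4-O-isopropylidene-2-deoxy-L-erythro-pentopyranose
Conditions: 2-methoxypropene (1.3 equiv), PPTS (cat.), EtOAc, 0 °C → rt
Reagents that add atoms: 2-methoxypropene, C=C(C)OC
Why: Acid-catalysed acetalisation (kinetic acetonide formation with an enol ether) should tie up the cis-3,4-diol of the pyranose form so that only the hemiacetal hydroxyl stays free; no stereocenter is formed or touched.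

Step 2
Reactants: 2 3,4-O-isopropylidene-2-deoxy-L-erythro-pentopyranose
Product: 3 [(4S,5R)-2,2-dimethyl-5-(prop-2-enyl)-1,3-dioxolan-4-yl]methanol
Conditions: Ph3PCH3Br (3 equiv), KOt-Bu (3 equiv), THF, 0 °C → rt
Reagents that add atoms: methylenetriphenylphosphorane (made in the flask from methyltriphenylphosphonium bromide and KOt-Bu), C=P(c1ccccc1)(c1ccccc1)c1ccccc1
Why: Wittig methylenation of the open-chain aldehyde that is in equilibrium with the lactol should install the terminal alkene and release the primary hydroxyl, the two dioxolane stereocenters being carried over unchanged.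

Step 3
Reactants: 3 [(4S,5R)-2,2-dimethyl-5-(prop-2-enyl)-1,3-dioxolan-4-yl]methanol
Product: 5 (4R,5R)-2,2-dimethyl-5-(prop-2-enyl)-1,3-dioxolane-4-carboxylic acid, via acetonide aldehyde 4 (not isolated)
Conditions: TEMPO (0.2 equiv), PhI(OAc)2 (2.2 equiv), MeCN/H2O 1:1, rt
Reagents that add atoms: water, O
Why: Nitroxyl-catalysed (TEMPO) oxidation with PhI(OAc)2 in aqueous acetonitrile should take the primary alcohol through aldehyde 4 and its hydrate to the acid while the terminal alkene and the acetonide, which also blocks glycol cleavage, stay intact.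

Step 4
Reactants: 5 (4R,5R)-2,2-dimethyl-5-(prop-2-enyl)-1,3-dioxolane-4-carboxylic acid
Product: 6 methyl (2R,3R)-2,3-dihydroxyhex-5-enoate
Conditions: HCl (1.25 M in MeOH), 0 °C → rt
Reagents that add atoms: methanol, CO
Why: Fischer esterification and acid-catalysed acetonide cleavage should run together in methanolic HCl, the water released by the esterification hydrolysing the acetal to acetone, without touching either stereocenter.

Step 5
Reactants: 6 methyl (2R,3R)-2,3-dihydroxyhex-5-enoate
Product: 7 methyl (2R,3R,5R)-3-hydroxy-5-(hydroxymethyl)oxolane-2-carboxylate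
Conditions: Co(modp)2 (15 mol %; modp = 1-morpholinocarbamoyl-4,4-dimethylpentane-1,3-dionate), t-BuOOH (10 mol %), O2 (1 atm), i-PrOH, 55 °C
Reagents that add atoms: dioxygen, O=O
Why: Mukaiyama aerobic oxidative cyclization: the hydroxyl on the ester-bearing carbon should close 5-exo onto the alkene under cobalt mediation and the primary radical is trapped by O2 to give the hydroxymethyl group, the new oxolane C5 stereocenter being set by substrate control trans to the C2 ester (2,5-trans rule) and cis to the C3 hydroxyl (2,4-cis rule), two preferences that reinforce each other here.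

Step 6
Reactants: 7 methyl (2R,3R,5R)-3-hydroxy-5-(hydroxymethyl)oxolane-2-carboxylate
Product: 8 methyl (2R,3R,5R)-5-formyl-3-hydroxyoxolane-2-carboxylate
Conditions: TEMPO (0.1 equiv), PhI(OAc)2 (1.1 equiv), CH2Cl2, rt; used crude
Reagents that add atoms: none
Why: TEMPO/PhI(OAc)2 oxidation is selective for primary over secondary alcohols and stops at the aldehyde in dry CH2Cl2 under nearly neutral conditions, which should leave the ring hydroxyl and the epimerisable oxolane C5 center untouched.

Step 7
Reactants: 8 methyl (2R,3R,5R)-5-formyl-3-hydroxyoxolane-2-carboxylate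
Product: 9 methyl (2R,3R,5R)-3-hydroxy-5-[(E)-2-iodoethenyl]oxolane-2-carboxylate
Conditions: CrCl2 (6 equiv), CHI3 (2 equiv), THF/1,4-dioxane 1:6, 0 °C → rt, dark
Reagents that add atoms: iodoform, IC(I)I
Why: Takai olefination: the geminal dichromium reagent from iodoform should add to the aldehyde and eliminate to the (E)-vinyl iodide under non-basic conditions that tolerate the free hydroxyl, the ester and the α-alkoxy stereocenter.

Step 8
Reactants: 10 (E)-pent-2-en-4-yn-1-ol
Product: 11 (2E,4E)-5-(tributylstannyl)penta-2,4-dien-1-ol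
Conditions: Bu3SnH (1.1 equiv), PdCl2(PPh3)2 (2 mol %), THF, 0 °C
Reagents that add atoms: tributyltin hydride, CCCC[SnH](CCCC)CCCC
Why: Palladium-catalysed hydrostannation adds H and Sn syn across the terminal alkyne with tin at the unsubstituted carbon, which should give the (2E,4E)-dienylstannane.

Step 9
Reactants: 11 (2E,4E)-5-(tributylstannyl)penta-2,4-dien-1-ol
Product: 12 (2E,4E)-5-(tributylstannyl)penta-2,4-dienal
Conditions: MnO2 (excess), CH2Cl2, rt
Reagents that add atoms: none
Why: MnO2 oxidation is selective for allylic alcohols and should give the conjugated dienal without cleaving the vinyl–tin bond or isomerising the alkenes.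

Step 10
Reactants: 9 methyl (2R,3R,5R)-3-hydroxy-5-[(E)-2-iodoethenyl]oxolane-2-carboxylate; 12 (2E,4E)-5-(tributylstannyl)penta-2,4-dienal
Product: 13 methyl (2R,3R,5R)-3-hydroxy-5-[(1E,3E,5E)-7-oxohepta-1,3,5-trienyl]oxolane-2-carboxylate
Conditions: PdCl2(MeCN)2 (5 mol %), DMF, rt, dark
Reagents that add atoms: none
Why: Stille coupling of a vinyl iodide with a vinylstannane is stereoretentive at both partners and neutral, so the aldehyde, the ester and the free hydroxyl should survive and the all-E trienal result.

Step 11
Reactants: 13 methyl (2R,3R,5R)-3-hydroxy-5-[(1E,3E,5E)-7-oxohepta-1,3,5-trienyl]oxolane-2-carboxylate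
Product: 14 methyl (2R,3R,5R)-3-hydroxy-5-[(1E,3E,5E,7E)-8-iodoocta-1,3,5,7-tetraenyl]oxolane-2-carboxylate
Conditions: CrCl2 (6 equiv), CHI3 (2 equiv), THF/1,4-dioxane 1:6, 0 °C → rt, dark
Reagents that add atoms: iodoform, IC(I)I
Why: Takai olefination of the conjugated aldehyde should give the terminal (E)-vinyl iodide, divalent chromium reacting with the aldehyde in preference to the ester.

Step 12
Reactants: 14 methyl (2R,3R,5R)-3-hydroxy-5-[(1E,3E,5E,7E)-8-iodoocta-1,3,5,7-tetraenyl]oxolane-2-carboxylate
Product: 15 (2R,3R,5R)-3-hydroxy-5-[(1E,3E,5E,7E)-8-iodoocta-1,3,5,7-tetraenyl]oxolane-2-carboxylic acid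
Conditions: LiOH·H2O (3 equiv), THF/H2O 3:1, 0 °C; then 1 M HCl to pH 3, 0 °C, dark
Reagents that add atoms: lithium hydroxide, [Li+].[OH-]
Why: Saponification of the methyl ester with LiOH at 0 °C, followed by cold acidification only to pH 3, should free the acid without epimerising the carboxyl-bearing carbon or ionising the polyenylic C–O bond of the ring.

Step 13
Reactants: 16 (R)-2-methylbutan-1-ol
Product: 17 (R)-2-methylbutanal
Conditions: TEMPO (1 mol %), KBr (10 mol %), NaOCl (1.1 equiv), NaHCO3 buffer, CH2Cl2/H2O, 0 °C; used as a dried CH2Cl2 solution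
Reagents that add atoms: none
Why: TEMPO/hypochlorite oxidation in a buffered two-phase system is fast at 0 °C and should deliver the α-branched aldehyde without racemisation, the stereocenter coming from the alcohol.

Step 14
Reactants: 17 (R)-2-methylbutanal
Product: 18 (1E,3R)-1-iodo-3-methylpent-1-ene
Conditions: CrCl2 (6 equiv), CHI3 (2 equiv), THF, 0 °C → rt, dark
Reagents that add atoms: iodoform, IC(I)I
Why: Takai olefination is non-basic and should turn the α-chiral aldehyde into the (E)-vinyl iodide with its configuration intact.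

Step 15
Reactants: 18 (1E,3R)-1-iodo-3-methylpent-1-ene; 19 N,N'-dimethoxy-N,N'-dimethyloxamide; 20 (E)-1,2-bis(tributylstannyl)ethene
Product: 25 (1E,5E,7R)-7-methyl-1-(tributylstannyl)nona-1,5-diene-3,4-dione, via vinyllithium 21 (not isolated), via mono-adduct alkoxide 22 (not isolated), via stannylvinyllithium 23 (not isolated), via bis-adduct dialkoxide 24 (not isolated)
Conditions: 18, t-BuLi (2.0 equiv), Et2O, −78 °C, then 19 (1.0 equiv), THF, −78 °C; 20 (1.05 equiv), n-BuLi (1.0 equiv), THF, −78 °C, added by cannula, −78 → −40 °C; AcOH, −78 °C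
Reagents that add atoms: none
Why: Weinreb ketone synthesis carried out twice on one bis-amide: iodine–lithium exchange (retention) gives vinyllithium 21, whose adduct 22 persists as a chelated tetrahedral alkoxide that masks the first carbonyl while stannylvinyllithium 23 (from tin–lithium exchange) adds to the second amide, and protonation of 24 collapses both hemiaminals to the 1,2-dione.

Step 16
Reactants: 25 (1E,5E,7R)-7-methyl-1-(tributylstannyl)nona-1,5-diene-3,4-dione
Product: 26 (1E,5E,7R)-1-iodo-7-methylnona-1,5-diene-3,4-dione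
Conditions: I2 (1.05 equiv), CH2Cl2, 0 °C, dark
Reagents that add atoms: iodine, II
Why: Iododestannylation (electrophilic ipso substitution at the vinyl carbon) is fast and stereoretentive at 0 °C, while the electron-poor enone alkenes should not add iodine.

Step 17
Reactants: 26 (1E,5E,7R)-1-iodo-7-methylnona-1,5-diene-3,4-dione; 20 (E)-1,2-bis(tributylstannyl)ethene; 15 (2R,3R,5R)-3-hydroxy-5-[(1E,3E,5E,7E)-8-iodoocta-1,3,5,7-tetraenyl]oxolane-2-carboxylic acid
Product: 28 (2R,3R,5R)-3-hydroxy-5-[(1E,3E,5E,7E,9E,11E,15E,17R)-17-methyl-13,14-dioxononadeca-1,3,5,7,9,11,15-heptaenyl]oxolane-2-carboxylic acid, via dienylstannane 27 (not isolated)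
Conditions: 20 (1.0 equiv), Pd2(dba)3 (3 mol %), AsPh3 (12 mol %), DMF, 0 °C, slow addition of 26 (1.0 equiv), then rt; then 15 (0.8 equiv), i-Pr2NEt (1.0 equiv), CuI (20 mol %), rt, dark; aqueous KF/citrate (pH 4) work-up
Reagents that add atoms: none
Why: Zerovalent palladium inserts into the C–I bond of the vinylogous acyl iodide 26, one tin of 20 transmetalates and reductive elimination gives dienylstannane 27 (C9–C10 bond), and after 15 is added a second oxidative addition, copper-assisted transmetalation of 27 and reductive elimination form the C11–C12 bond and release the target. The closest known reaction type is the Stille coupling used as a double stitching of two alkenyl iodides with (E)-1,2-bis(tributylstannyl)ethene. No ring is closed and no stereocenter is formed, and the geometry of the alkenes is kept because oxidative addition, transmetalation and reductive elimination are all stereoretentive. The step needs mono-coupling in the first stage, which is secured by slow addition of 26 to 20 and by the dione acceptor, which makes the remaining C–Sn bond of 27 far less nucleophilic than those of 20 until CuI is added. It also needs tolerance of the free acid, the hydroxyl and the base-sensitive 1,2-dione, which is secured by neutral conditions, by the arsine ligand that does not attack the dione, and by holding the acid as its ammonium carboxylate to suppress protodestannylation.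

**Compound list**

1 | 2-deoxy-L-ribose (2-deoxy-L-erythro-pentose, drawn as the open-chain aldehyde) | O=CC[C@@H](O)[C@@H](O)CO | starting material
2 | 3,4-O-isopropylidene-2-deoxy-L-erythro-pentopyranose (anomeric mixture) | OC1C[C@H]2OC(C)(C)O[C@H]2CO1 | intermediate
3 | [(4S,5R)-2,2-dimethyl-5-(prop-2-enyl)-1,3-dioxolan-4-yl]methanol | C=CC[C@H]1OC(C)(C)O[C@H]1CO | intermediate
4 | (4R,5R)-2,2-dimethyl-5-(prop-2-enyl)-1,3-dioxolane-4-carbaldehyde | C=CC[C@H]1OC(C)(C)O[C@H]1C=O | intermediate
5 | (4R,5R)-2,2-dimethyl-5-(prop-2-enyl)-1,3-dioxolane-4-carboxylic acid | C=CC[C@H]1OC(C)(C)O[C@H]1C(=O)O | intermediate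
6 | methyl (2R,3R)-2,3-dihydroxyhex-5-enoate | C=CC[C@@H](O)[C@H](C(=O)OC)O | intermediate
7 | methyl (2R,3R,5R)-3-hydroxy-5-(hydroxymethyl)oxolane-2-carboxylate | OC[C@H]1C[C@@H](O)[C@H](C(=O)OC)O1 | intermediate
8 | methyl (2R,3R,5R)-5-formyl-3-hydroxyoxolane-2-carboxylate | O=C[C@H]1C[C@@H](O)[C@H](C(=O)OC)O1 | intermediate
9 | methyl (2R,3R,5R)-3-hydroxy-5-[(E)-2-iodoethenyl]oxolane-2-carboxylate | I/C=C/[C@H]1C[C@@H](O)[C@H](C(=O)OC)O1 | intermediate
10 | (E)-pent-2-en-4-yn-1-ol | C#C/C=C/CO | starting material
11 | (2E,4E)-5-(tributylstannyl)penta-2,4-dien-1-ol | CCCC[Sn](CCCC)(CCCC)/C=C/C=C/CO | intermediate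
12 | (2E,4E)-5-(tributylstannyl)penta-2,4-dienal | CCCC[Sn](CCCC)(CCCC)/C=C/C=C/C=O | intermediate
13 | methyl (2R,3R,5R)-3-hydroxy-5-[(1E,3E,5E)-7-oxohepta-1,3,5-trienyl]oxolane-2-carboxylate | O=C/C=C/C=C/C=C/[C@H]1C[C@@H](O)[C@H](C(=O)OC)O1 | intermediate
14 | methyl (2R,3R,5R)-3-hydroxy-5-[(1E,3E,5E,7E)-8-iodoocta-1,3,5,7-tetraenyl]oxolane-2-carboxylate | I/C=C/C=C/C=C/C=C/[C@H]1C[C@@H](O)[C@H](C(=O)OC)O1 | intermediate
15 | (2R,3R,5R)-3-hydroxy-5-[(1E,3E,5E,7E)-8-iodoocta-1,3,5,7-tetraenyl]oxolane-2-carboxylic acid | I/C=C/C=C/C=C/C=C/[C@H]1C[C@@H](O)[C@H](C(=O)O)O1 | intermediate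
16 | (R)-2-methylbutan-1-ol | CC[C@@H](C)CO | starting material
17 | (R)-2-methylbutanal | CC[C@@H](C)C=O | intermediate
18 | (1E,3R)-1-iodo-3-methylpent-1-ene | CC[C@@H](C)/C=C/I | intermediate
19 | N,N'-dimethoxy-N,N'-dimethyloxamide | CON(C)C(=O)C(=O)N(C)OC | starting material
20 | (E)-1,2-bis(tributylstannyl)ethene | CCCC[Sn](CCCC)(CCCC)/C=C/[Sn](CCCC)(CCCC)CCCC | starting material
21 | [(1E,3R)-3-methylpent-1-enyl]lithium | CC[C@@H](C)/C=C/[Li] | intermediate
22 | lithium (3E,5R)-1,2-bis[methoxy(methyl)amino]-5-methyl-1-oxohept-3-en-2-olate (hemiaminal carbon unassigned) | CC[C@@H](C)/C=C/C(O[Li])(N(C)OC)C(=O)N(C)OC | intermediate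
23 | [(E)-2-(tributylstannyl)ethenyl]lithium | [Li]/C=C/[Sn](CCCC)(CCCC)CCCC | intermediate
24 | dilithium (1E,5E,7R)-3,4-bis[methoxy(methyl)amino]-7-methyl-1-(tributylstannyl)nona-1,5-diene-3,4-diolate (hemiaminal carbons unassigned) | CC[C@@H](C)/C=C/C(O[Li])(N(C)OC)C(O[Li])(N(C)OC)/C=C/[Sn](CCCC)(CCCC)CCCC | intermediate
25 | (1E,5E,7R)-7-methyl-1-(tributylstannyl)nona-1,5-diene-3,4-dione | CC[C@@H](C)/C=C/C(=O)C(=O)/C=C/[Sn](CCCC)(CCCC)CCCC | intermediate
26 | (1E,5E,7R)-1-iodo-7-methylnona-1,5-diene-3,4-dione | CC[C@@H](C)/C=C/C(=O)C(=O)/C=C/I | intermediate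
27 | (1E,3E,7E,9R)-9-methyl-1-(tributylstannyl)undeca-1,3,7-triene-5,6-dione | CC[C@@H](C)/C=C/C(=O)C(=O)/C=C/C=C/[Sn](CCCC)(CCCC)CCCC | intermediate
28 | (2R,3R,5R)-3-hydroxy-5-[(1E,3E,5E,7E,9E,11E,15E,17R)-17-methyl-13,14-dioxononadeca-1,3,5,7,9,11,15-heptaenyl]oxolane-2-carboxylic acid (CNP0156165.1) | CC[C@@H](C)/C=C/C(=O)C(=O)/C=C/C=C/C=C/C=C/C=C/C=C/[C@H]1C[C@@H](O)[C@H](C(=O)O)O1 | target

**Step count and risks**

Total step count: 17. Longest linear sequence: 11 steps (steps 1–7, 10–12 and 17, from 2-deoxy-L-ribose).

Steps most likely to fail: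

1. Step 17. What may go wrong: over-coupling of the linchpin in the first stage (both tin atoms reacting with 26), protonolysis of the stannane or of the vinylcopper species by the free carboxylic acid in the second stage, and light- or metal-induced isomerisation or decomposition of the hexaene-dione. The fallback sets out from 26 (with 20 and 14) and comes back to the route at 28. 26 would be coupled with a three-fold excess of 20 under the first-stage conditions and stannane 27 isolated. 27 would then be joined by Stille coupling (Pd2(dba)3, AsPh3, CuI, DMF, rt, dark) to the methyl ester 14 instead of the acid, to give methyl (2R,3R,5R)-3-hydroxy-5-[(1E,3E,5E,7E,9E,11E,15E,17R)-17-methyl-13,14-dioxononadeca-1,3,5,7,9,11,15-heptaenyl]oxolane-2-carboxylate F1. The ester would be cleaved last by an esterase (pig liver esterase, pH 7 phosphate buffer, DMSO cosolvent) to give 28, so that the acid is masked during C–C bond formation and released enzymatically under neutral conditions.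

2. Step 5. What may go wrong: slow or unselective ring closure, because cobalt may be sequestered by the vicinal diol and α-hydroxy ester, the electron-poor hydroxyl may add sluggishly, and hydration of the alkene may compete. The fallback sets out from 6 and comes back at 8, bypassing step 6. Iodoetherification of 6 (I2, NaHCO3, MeCN, 0 °C, 5-exo) would give methyl (2R,3R,5R)-3-hydroxy-5-(iodomethyl)oxolane-2-carboxylate F2, the 2,5-trans isomer being separated from its epimer by chromatography. Oxidation of the primary iodide with trimethylamine N-oxide in DMSO (Kornblum-type oxidation) would then give aldehyde 8 directly.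

3. Step 15. What may go wrong: loss of chemoselectivity in the double acyl substitution, namely the first vinyllithium adding twice, collapse of the first tetrahedral alkoxide before the second addition with attack on the freed ketone, or conjugate addition of liberated N,O-dimethylhydroxylamine on quenching. The fallback sets out from 17 and comes back at 27, so that steps 14–16 are not needed. Oxalyl chloride and methylenetriphenylphosphorane (four equivalents, transylidation) would give 1,4-bis(triphenyl-λ5-phosphanylidene)butane-2,3-dione F3. Wittig reaction of F3 with 17 (one equivalent, toluene, 60 °C) would give the keto ylide (4E,6R)-6-methyl-1-(triphenyl-λ5-phosphanylidene)oct-4-ene-2,3-dione F4. A second Wittig reaction of F4 with (E)-3-(tributylstannyl)prop-2-enal F5 (from commercial (E)-3-(tributylstannyl)prop-2-en-1-ol and MnO2) would give stannane 27, which then enters the second stage of step 17 with 15.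

Further compounds
F1 | step 17 | methyl (2R,3R,5R)-3-hydroxy-5-[(1E,3E,5E,7E,9E,11E,15E,17R)-17-methyl-13,14-dioxononadeca-1,3,5,7,9,11,15-heptaenyl]oxolane-2-carboxylate | CC[C@@H](C)/C=C/C(=O)C(=O)/C=C/C=C/C=C/C=C/C=C/C=C/[C@H]1C[C@@H](O)[C@H](C(=O)OC)O1
F2 | step 5 | methyl (2R,3R,5R)-3-hydroxy-5-(iodomethyl)oxolane-2-carboxylate | IC[C@H]1C[C@@H](O)[C@H](C(=O)OC)O1
F3 | step 15 | 1,4-bis(triphenyl-λ5-phosphanylidene)butane-2,3-dione | O=C(C=P(c1ccccc1)(c1ccccc1)c1ccccc1)C(=O)C=P(c1ccccc1)(c1ccccc1)c1ccccc1
F4 | step 15 | (4E,6R)-6-methyl-1-(triphenyl-λ5-phosphanylidene)oct-4-ene-2,3-dione | CC[C@@H](C)/C=C/C(=O)C(=O)C=P(c1ccccc1)(c1ccccc1)c1ccccc1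
F5 | step 15 | (E)-3-(tributylstannyl)prop-2-enal | O=C/C=C/[Sn](CCCC)(CCCC)CCCC
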